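**Strategy.** The plan builds ring B (C3a, C4, C5, C6, C7, C7a) of the dihydrobenzofuran from scratch instead of functionalising an arene. Its O1 on C7a, OMe on C7 and CH2 on C5 coincide with C3, C4 and C6 of a 2-pyrone, and C3a/C4 correspond to an alkyne. The precursor is a 3-alkoxy-4-methoxy-6-(silyloxymethyl)-2-pyrone whose C3 oxygen carries an anti (1S,2R)-1-aryl-2-(benzyloxymethyl)but-3-ynyl chain. One thermolysis should form C3a-C7a and C4-C5, expel CO2, and close the dihydrofuran and ring B together, with C2/C3 preset. The lactone half follows by auxiliary-controlled succinate alkylation, lactonisation, trans-selective benzylation and one hydrogenolysis.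

Key step: step 12

Assumption: the facial sense of the transfer hydrogenation and the chirality relay of the allenylzinc addition are taken from the accepted models for alkynyl ketones and propargylic mesylates. If the alkoxymethyl group reversed the first, the enantiomeric catalyst would be used and nothing else would change.

Abbreviation: DBF = (2S,3R)-2-[4-(benzyloxy)-3-methoxyphenyl]-3-[(benzyloxy)methyl]-7-methoxy-2,3-dihydrobenzofuran-5-yl.

**Step 1**
Reactants: 1 methyl glycolate
Product: 2 methyl 2-[(tert-butyldimethylsilyl)oxy]acetate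
Conditions: TBSCl, imidazole, DMF, rt
Reagents that add atoms: tert-butyldimethylsilyl chloride, CC(C)(C)[Si](C)(C)Cl
Why: Imidazole-promoted silyl ether formation on the only hydroxyl group masks the future C5 benzylic oxygen in a form that withstands base, carbenoid and heat.

**Step 2**
Reactants: 3 methyl acetoacetate; 2 methyl 2-[(tert-butyldimethylsilyl)oxy]acetate
Product: 5 methyl 6-[(tert-butyldimethylsilyl)oxy]-3,5-dioxohexanoate, via sodium lithium dianion 4 (not isolated)
Conditions: NaH, then n-BuLi, THF, 0 °C; then 2, -78 to 0 °C (dianion in excess)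
Reagents that add atoms: none
Why: In this Huckin-Weiler dianion acylation (crossed Claisen condensation) the terminal carbanion of 4 is the more nucleophilic site and attacks the ester of 2, while excess dianion absorbs the acidic proton of the tricarbonyl product.

**Step 3**
Reactants: 5 methyl 6-[(tert-butyldimethylsilyl)oxy]-3,5-dioxohexanoate
Product: 6 6-{[(tert-butyldimethylsilyl)oxy]methyl}-4-hydroxy-2H-pyran-2-one
Conditions: DBU, toluene, reflux
Reagents that add atoms: none
Why: Base-induced enol lactonisation of a 3,5-dioxo ester is the standard entry to 6-substituted 4-hydroxy-2-pyrones and is driven by conjugation and loss of methanol.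

**Step 4**
Reactants: 6 6-{[(tert-butyldimethylsilyl)oxy]methyl}-4-hydroxy-2H-pyran-2-one
Product: 7 6-{[(tert-butyldimethylsilyl)oxy]methyl}-3-diazo-2H-pyran-2,4(3H)-dione
Conditions: 4-acetamidobenzenesulfonyl azide, Et3N, MeCN, 0 °C to rt
Reagents that add atoms: 4-acetamidobenzenesulfonyl azide, CC(=O)Nc1ccc(cc1)S(=O)(=O)N=[N+]=[N-]
Why: Regitz diazo transfer occurs at the activated C3 of the pyran-2,4-dione tautomer, a reaction established for 4-hydroxy-6-methyl-2-pyrone.

**Step 5**
Reactants: 8 benzyloxyacetaldehyde; 9 trimethylsilylacetylene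
Product: 11 rac-1-(benzyloxy)-4-(trimethylsilyl)but-3-yn-2-ol, via lithium trimethylsilylacetylide 10 (not isolated)
Conditions: 9, n-BuLi, THF, -78 °C; then 8
Reagents that add atoms: none
Why: This is a 1,2-addition of a lithium acetylide to an aldehyde, and the new centre is left uncontrolled because step 6 erases it.

**Step 6**
Reactants: 11 rac-1-(benzyloxy)-4-(trimethylsilyl)but-3-yn-2-ol
Product: 12 1-(benzyloxy)-4-(trimethylsilyl)but-3-yn-2-one
Conditions: Dess-Martin periodinane, CH2Cl2, rt
Reagents that add atoms: none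
Why: Dess-Martin oxidation of a propargylic alcohol runs under neutral conditions that leave the C-silyl group and the benzyl ether untouched.

**Step 7**
Reactants: 12 1-(benzyloxy)-4-(trimethylsilyl)but-3-yn-2-one
Product: 13 (S)-1-(benzyloxy)-4-(trimethylsilyl)but-3-yn-2-ol
Conditions: RuCl[(R,R)-TsDPEN](p-cymene) (1 mol %), i-PrOH, rt
Reagents that add atoms: none
Why: In this Noyori asymmetric transfer hydrogenation the alkyne fills the π-recognition site of the catalyst, so the (R,R) complex should give the carbinol that is spatially analogous to (R)-but-3-yn-2-ol and is named S here only because CH2OBn outranks the alkyne.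

**Step 8**
Reactants: 13 (S)-1-(benzyloxy)-4-(trimethylsilyl)but-3-yn-2-ol
Product: 14 (S)-1-(benzyloxy)-4-(trimethylsilyl)but-3-yn-2-yl methanesulfonate
Conditions: MsCl, Et3N, CH2Cl2, -78 to 0 °C
Reagents that add atoms: methanesulfonyl chloride, CS(=O)(=O)Cl
Why: O-sulfonylation of a secondary alcohol proceeds with retention because the C-O bond is not touched.

**Step 9**
Reactants: 14 (S)-1-(benzyloxy)-4-(trimethylsilyl)but-3-yn-2-yl methanesulfonate; 15 4-(benzyloxy)-3-methoxybenzaldehyde
Product: 17 (1S,2R)-1-[4-(benzyloxy)-3-methoxyphenyl]-2-[(benzyloxy)methyl]-4-(trimethylsilyl)but-3-yn-1-ol, via allenylzinc mesylate 16 (not isolated)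
Conditions: Pd(OAc)2 (5 mol %), PPh3 (5 mol %), Et2Zn (3 equiv), THF, -78 to -20 °C, aldehyde present from the start
Reagents that add atoms: none
Why: In this Marshall-type palladium/zinc umpolung propargylation, zerovalent palladium displaces the mesylate anti (SN2'), retentive transmetalation gives the chiral allenylzinc 16, and a cyclic SE2' addition on the zinc-bearing face relays the mesylate centre with overall inversion into C2 (R) while the aryl group turns away from CH2OBn to set C1 (S, anti), the minor syn isomer being removed by chromatography.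

**Step 10**
Reactants: 17 (1S,2R)-1-[4-(benzyloxy)-3-methoxyphenyl]-2-[(benzyloxy)methyl]-4-(trimethylsilyl)but-3-yn-1-ol; 7 6-{[(tert-butyldimethylsilyl)oxy]methyl}-3-diazo-2H-pyran-2,4(3H)-dione
Product: 18 3-{[(1S,2R)-1-[4-(benzyloxy)-3-methoxyphenyl]-2-[(benzyloxy)methyl]-4-(trimethylsilyl)but-3-yn-1-yl]oxy}-6-{[(tert-butyldimethylsilyl)oxy]methyl}-4-hydroxy-2H-pyran-2-one
Conditions: Rh2(OAc)4 (2 mol %), PhF, 80 °C, slow addition of 7 (1.5 equiv)
Reagents that add atoms: none
Why: In this rhodium-carbenoid O-H insertion, known for cyclic 2-diazo-1,3-dicarbonyl compounds and alcohols, the hydroxyl oxygen captures the carbenoid and proton transfer with enolisation gives the 3-alkoxy-4-hydroxypyrone, C1 keeps its configuration because its C-O bond is never broken, and the C-silyl cap shields the alkyne from cyclopropenation or furan formation.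

**Step 11**
Reactants: 18 3-{[(1S,2R)-1-[4-(benzyloxy)-3-methoxyphenyl]-2-[(benzyloxy)methyl]-4-(trimethylsilyl)but-3-yn-1-yl]oxy}-6-{[(tert-butyldimethylsilyl)oxy]methyl}-4-hydroxy-2H-pyran-2-one
Product: 20 3-{[(1S,2R)-1-[4-(benzyloxy)-3-methoxyphenyl]-2-[(benzyloxy)methyl]but-3-yn-1-yl]oxy}-6-{[(tert-butyldimethylsilyl)oxy]methyl}-4-methoxy-2H-pyran-2-one, via potassium pyronate 19 (not isolated)
Conditions: K2CO3, MeOH, 0 °C to rt; evaporate; Me2SO4, acetone, 40 °C
Reagents that add atoms: dimethyl sulfate, COS(=O)(=O)OC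
Why: Base-catalysed methanolytic C-desilylation is run on the pyronate anion 19, which resists ring opening, and Williamson-type O-methylation with dimethyl sulfate in acetone then favours the 4-methoxy-2-pyrone over the 2-methoxy-4-pyrone isomer.

**Step 12**
Reactants: 20 3-{[(1S,2R)-1-[4-(benzyloxy)-3-methoxyphenyl]-2-[(benzyloxy)methyl]but-3-yn-1-yl]oxy}-6-{[(tert-butyldimethylsilyl)oxy]methyl}-4-methoxy-2H-pyran-2-one
Product: 22 (2S,3R)-2-[4-(benzyloxy)-3-methoxyphenyl]-3-[(benzyloxy)methyl]-5-{[(tert-butyldimethylsilyl)oxy]methyl}-7-methoxy-2,3-dihydrobenzofuran, via bridged lactone adduct 21 (not isolated)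
Conditions: 1,2-dichlorobenzene (0.01 M), BHT (0.1 equiv), 2,6-di-tert-butylpyridine (0.2 equiv), 190 °C, sealed tube, Ar
Reagents that add atoms: none
Why: Proposed new method: the terminal alkyne adds across pyrone C3 and C6 in a concerted thermal [4+2] cycloaddition to give the 2-oxabicyclo[2.2.2]octadienone 21, which aromatises at once by retro-[4+2] loss of CO2, an irreversible exit that drains any unfavourable pre-equilibrium. The closest known reaction type is the intramolecular 2-pyrone/alkyne Diels-Alder/decarboxylation benzannulation run through carbon or nitrogen tethers, together with oxygen-tethered alkyne cycloadditions of azadienes such as 1,2,4-triazines; an oxygen tether on C3 of an electron-rich 3,4-dialkoxypyrone is the untested element. The dihydrofuran closes as the five-membered ring of a type 1 intramolecular Diels-Alder reaction (three-atom tether O1-C2-C3 anchored on diene terminus C3), and ring B closes as the six-membered ring of the cycloaddition itself (bonds C3a-C7a and C4-C5). No lasting stereocentre is created, because the two bridgeheads of 21 vanish with CO2, so either pyrone face may react and C2/C3 are simply carried over from 17. The selectivity needed is regiochemical and chemical: the short tether lets only the internal alkyne carbon reach C3, the flanking C2 carbonyl and C4 methoxy group twist the C3-O bond out of the pyrone plane so that the alkyne already lies over the diene face, and the two tether substituents favour the folded rotamer. Because diene and dienophile are electronically unmatched the reaction relies on this proximity and on heat, so an apolar solvent, high dilution, BHT and a hindered base are used to keep the ionisable benzylic C2-O1 ether from heterolysis or elimination.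

**Step 13**
Reactants: 22 (2S,3R)-2-[4-(benzyloxy)-3-methoxyphenyl]-3-[(benzyloxy)methyl]-5-{[(tert-butyldimethylsilyl)oxy]methyl}-7-methoxy-2,3-dihydrobenzofuran
Product: 23 DBF-CH2Br [(2S,3R)-5-(bromomethyl)-2-[4-(benzyloxy)-3-methoxyphenyl]-3-[(benzyloxy)methyl]-7-methoxy-2,3-dihydrobenzofuran]
Conditions: Ph3PBr2, CH2Cl2, 0 °C to rt; short silica plug, used at once
Reagents that add atoms: triphenylphosphine dibromide, BrP(Br)(c1ccccc1)(c1ccccc1)c1ccccc1
Why: Direct conversion of a silyl ether into a bromide with Ph3PBr2 (Appel-type oxyphosphonium displacement) is fastest at the electron-rich primary benzylic position and leaves the benzyl ethers alone under near-neutral conditions.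

**Step 14**
Reactants: 24 4-tert-butoxy-4-oxobutanoic acid (mono-tert-butyl succinate); 25 (R)-4-benzyloxazolidin-2-one
Product: 27 tert-butyl 4-[(4R)-4-benzyl-2-oxooxazolidin-3-yl]-4-oxobutanoate, via mixed pivalic anhydride 26 (not isolated)
Conditions: 24, PivCl, Et3N, THF, -20 °C; then 25, LiCl, rt
Reagents that add atoms: none
Why: N-acylation of the oxazolidinone through a mixed pivalic anhydride (LiCl/Et3N protocol) occurs at the less hindered succinyl carbonyl.

**Step 15**
Reactants: 27 tert-butyl 4-[(4R)-4-benzyl-2-oxooxazolidin-3-yl]-4-oxobutanoate; 23 DBF-CH2Br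
Product: 29 tert-butyl (3R)-4-[(4R)-4-benzyl-2-oxooxazolidin-3-yl]-3-(DBF-methyl)-4-oxobutanoate, via sodium Z-enolate 28 (not isolated)
Conditions: 27 (1.5 equiv), NaN(SiMe3)2, THF, -78 °C; then 23, -78 to -40 °C
Reagents that add atoms: none
Why: In this Evans asymmetric alkylation the base removes the more acidic imide α-proton rather than the ester α-proton, and the chelated Z-enolate 28 accepts the benzylic bromide on the face opposite the auxiliary benzyl group, which sets the future lactone C4 as R.

**Step 16**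
Reactants: 29 tert-butyl (3R)-4-[(4R)-4-benzyl-2-oxooxazolidin-3-yl]-3-(DBF-methyl)-4-oxobutanoate
Product: 30 tert-butyl (3R)-3-(DBF-methyl)-4-hydroxybutanoate
Conditions: LiBH4, THF, 0 °C
Reagents that add atoms: none
Why: Chemoselective hydride cleavage of the activated N-acyloxazolidinone gives the primary alcohol while the hindered tert-butyl ester is spared and the stereocentre is not involved.

**Step 17**
Reactants: 30 tert-butyl (3R)-3-(DBF-methyl)-4-hydroxybutanoate
Product: 31 (4R)-4-(DBF-methyl)dihydrofuran-2(3H)-one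
Conditions: p-TsOH·H2O (0.1 equiv), CH2Cl2, rt
Reagents that add atoms: none
Why: Acid-catalysed intramolecular transesterification (5-exo-trig lactonisation of a γ-hydroxy ester) needs only catalytic acid, too mild to harm the trans-dihydrobenzofuran, which is in any case the thermodynamic isomer.

**Step 18**
Reactants: 32 [4-(benzyloxy)-3-methoxyphenyl]methanol
Product: 33 1-(benzyloxy)-4-(bromomethyl)-2-methoxybenzene
Conditions: PBr3, Et2O, 0 °C
Reagents that add atoms: phosphorus tribromide, BrP(Br)Br
Why: This is a standard bromination of a benzylic alcohol through its phosphite ester (SN2 displacement).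

**Step 19**
Reactants: 31 (4R)-4-(DBF-methyl)dihydrofuran-2(3H)-one; 33 1-(benzyloxy)-4-(bromomethyl)-2-methoxybenzene
Product: 35 (3R,4R)-3-[4-(benzyloxy)-3-methoxybenzyl]-4-(DBF-methyl)dihydrofuran-2(3H)-one, via lithium enolate 34 (not isolated)
Conditions: LiN(SiMe3)2, THF, -78 °C; then 33, DMPU, -78 to -40 °C
Reagents that add atoms: none
Why: In this diastereoselective lactone enolate alkylation, the usual route to trans-α,β-dibenzylbutyrolactone lignans, the bromide approaches the planar enolate anti to the C4 substituent and sets C3 as R (trans).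

**Step 20**
Reactants: 35 (3R,4R)-3-[4-(benzyloxy)-3-methoxybenzyl]-4-(DBF-methyl)dihydrofuran-2(3H)-one
Product: 36 lappaol A
Conditions: H2 (1 atm), Pd/C (10 %), EtOAc-EtOH, rt
Reagents that add atoms: none
Why: Catalytic hydrogenolysis removes two aryl benzyl ethers and one alkyl benzyl ether, and at ambient pressure and temperature the cyclic C2-O1 ether, the lactone and all four stereocentres are expected to persist.

**Compound list**

1 | methyl glycolate | COC(=O)CO | starting material
2 | methyl 2-[(tert-butyldimethylsilyl)oxy]acetate | COC(=O)CO[Si](C)(C)C(C)(C)C | intermediate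
3 | methyl acetoacetate | COC(=O)CC(C)=O | starting material
4 | sodium lithium dianion of methyl acetoacetate | [Na+].[Li+].COC([O-])=CC([O-])=C | intermediate
5 | methyl 6-[(tert-butyldimethylsilyl)oxy]-3,5-dioxohexanoate | COC(=O)CC(=O)CC(=O)CO[Si](C)(C)C(C)(C)C | intermediate
6 | 6-{[(tert-butyldimethylsilyl)oxy]methyl}-4-hydroxy-2H-pyran-2-one | CC(C)(C)[Si](C)(C)OCc1cc(O)cc(=O)o1 | intermediate
7 | 6-{[(tert-butyldimethylsilyl)oxy]methyl}-3-diazo-2H-pyran-2,4(3H)-dione | CC(C)(C)[Si](C)(C)OCC1=CC(=O)C(=[N+]=[N-])C(=O)O1 | intermediate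
8 | benzyloxyacetaldehyde | O=CCOCc1ccccc1 | starting material
9 | trimethylsilylacetylene | C#C[Si](C)(C)C | starting material
10 | lithium trimethylsilylacetylide | [Li]C#C[Si](C)(C)C | intermediate
11 | rac-1-(benzyloxy)-4-(trimethylsilyl)but-3-yn-2-ol | C[Si](C)(C)C#CC(O)COCc1ccccc1 | intermediate
12 | 1-(benzyloxy)-4-(trimethylsilyl)but-3-yn-2-one | C[Si](C)(C)C#CC(=O)COCc1ccccc1 | intermediate
13 | (S)-1-(benzyloxy)-4-(trimethylsilyl)but-3-yn-2-ol | C[Si](C)(C)C#C[C@H](O)COCc1ccccc1 | intermediate
14 | (S)-1-(benzyloxy)-4-(trimethylsilyl)but-3-yn-2-yl methanesulfonate | C[Si](C)(C)C#C[C@H](OS(C)(=O)=O)COCc1ccccc1 | intermediate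
15 | 4-(benzyloxy)-3-methoxybenzaldehyde | COc1cc(C=O)ccc1OCc1ccccc1 | starting material
16 | (aS)-[4-(benzyloxy)-1-(trimethylsilyl)buta-1,2-dien-1-yl]zinc methanesulfonate | C[Si](C)(C)C([Zn]OS(C)(=O)=O)=[C@]=C([H])COCc1ccccc1 | intermediate
17 | (1S,2R)-1-[4-(benzyloxy)-3-methoxyphenyl]-2-[(benzyloxy)methyl]-4-(trimethylsilyl)but-3-yn-1-ol | C[Si](C)(C)C#C[C@H](COCc1ccccc1)[C@@H](c1ccc(OCc2ccccc2)c(OC)c1)O | intermediate
18 | 3-O-[(1S,2R)-alkynyl(TMS)] 4-hydroxy-6-(silyloxymethyl)-2-pyrone (full name in step 10) | C[Si](C)(C)C#C[C@H](COCc1ccccc1)[C@@H](c1ccc(OCc2ccccc2)c(OC)c1)Oc1c(O)cc(CO[Si](C)(C)C(C)(C)C)oc1=O | intermediate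
19 | potassium 4-pyronate of C-desilylated 18 | [K+].C#C[C@H](COCc1ccccc1)[C@@H](c1ccc(OCc2ccccc2)c(OC)c1)Oc1c([O-])cc(CO[Si](C)(C)C(C)(C)C)oc1=O | intermediate
20 | cycloaddition precursor (full name in step 11) | C#C[C@H](COCc1ccccc1)[C@@H](c1ccc(OCc2ccccc2)c(OC)c1)Oc1c(OC)cc(CO[Si](C)(C)C(C)(C)C)oc1=O | intermediate
21 | 2-oxabicyclo[2.2.2]octa-5,7-dien-3-one adduct fused to the tetrahydrofuran ring (bridgeheads transient, left undefined) | O=C1OC2(CO[Si](C)(C)C(C)(C)C)C=C(OC)C13O[C@H](c1ccc(OCc4ccccc4)c(OC)c1)[C@@H](COCc1ccccc1)C3=C2 | intermediate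
22 | (2S,3R)-2-[4-(benzyloxy)-3-methoxyphenyl]-3-[(benzyloxy)methyl]-5-{[(tert-butyldimethylsilyl)oxy]methyl}-7-methoxy-2,3-dihydrobenzofuran | CC(C)(C)[Si](C)(C)OCc1cc(OC)c2c(c1)[C@H](COCc1ccccc1)[C@@H](c1ccc(OCc3ccccc3)c(OC)c1)O2 | intermediate
23 | DBF-CH2Br | BrCc1cc(OC)c2c(c1)[C@H](COCc1ccccc1)[C@@H](c1ccc(OCc3ccccc3)c(OC)c1)O2 | intermediate
24 | 4-tert-butoxy-4-oxobutanoic acid | CC(C)(C)OC(=O)CCC(=O)O | starting material
25 | (R)-4-benzyloxazolidin-2-one | O=C1N[C@H](Cc2ccccc2)CO1 | starting material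
26 | 4-tert-butoxy-4-oxobutanoic pivalic anhydride | CC(C)(C)OC(=O)CCC(=O)OC(=O)C(C)(C)C | intermediate
27 | tert-butyl 4-[(4R)-4-benzyl-2-oxooxazolidin-3-yl]-4-oxobutanoate | CC(C)(C)OC(=O)CCC(=O)N1[C@H](Cc2ccccc2)COC1=O | intermediate
28 | sodium Z-enolate of 27 | [Na+].CC(C)(C)OC(=O)C/C=C(\[O-])N1[C@H](Cc2ccccc2)COC1=O | intermediate
29 | tert-butyl (3R)-4-[(4R)-4-benzyl-2-oxooxazolidin-3-yl]-3-(DBF-methyl)-4-oxobutanoate | CC(C)(C)OC(=O)C[C@@H](Cc1cc(OC)c2c(c1)[C@H](COCc1ccccc1)[C@@H](c1ccc(OCc3ccccc3)c(OC)c1)O2)C(=O)N1[C@H](Cc2ccccc2)COC1=O | intermediate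
30 | tert-butyl (3R)-3-(DBF-methyl)-4-hydroxybutanoate | CC(C)(C)OC(=O)C[C@@H](Cc1cc(OC)c2c(c1)[C@H](COCc1ccccc1)[C@@H](c1ccc(OCc3ccccc3)c(OC)c1)O2)CO | intermediate
31 | (4R)-4-(DBF-methyl)dihydrofuran-2(3H)-one | O=C1C[C@@H](Cc2cc(OC)c3c(c2)[C@H](COCc2ccccc2)[C@@H](c2ccc(OCc4ccccc4)c(OC)c2)O3)CO1 | intermediate
32 | [4-(benzyloxy)-3-methoxyphenyl]methanol | COc1cc(CO)ccc1OCc1ccccc1 | starting material
33 | 1-(benzyloxy)-4-(bromomethyl)-2-methoxybenzene | COc1cc(CBr)ccc1OCc1ccccc1 | intermediate
34 | lithium enolate of 31 | [Li+].[O-]C1=C[C@@H](Cc2cc(OC)c3c(c2)[C@H](COCc2ccccc2)[C@@H](c2ccc(OCc4ccccc4)c(OC)c2)O3)CO1 | intermediate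
35 | (3R,4R)-3-[4-(benzyloxy)-3-methoxybenzyl]-4-(DBF-methyl)dihydrofuran-2(3H)-one (tri-O-benzyl lappaol A) | COc1cc(C[C@H]2C(=O)OC[C@@H]2Cc2cc(OC)c3c(c2)[C@H](COCc2ccccc2)[C@@H](c2ccc(OCc4ccccc4)c(OC)c2)O3)ccc1OCc1ccccc1 | intermediate
36 | lappaol A | COc1cc(C[C@H]2C(=O)OC[C@@H]2Cc2cc(OC)c3c(c2)[C@H](CO)[C@@H](c2ccc(O)c(OC)c2)O3)ccc1O | target

**Step count.** Total: 20 steps. Longest linear sequence: 14 steps (steps 5-13, 15-17, 19 and 20, counted from 8).

**Steps most likely to fail**

**First, step 12.** The cycloaddition may be too slow. At the temperature it needs, the benzylic C2-O1 ether may ionise or eliminate, or the pyrone may degrade, before the unactivated alkyne engages the electron-rich diene.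

The fallback uses known chemistry only. Ring B is bought and the dihydrofuran is closed by enantioselective carbenoid C-H insertion. It sets out from 33 and comes back at 22. Bromide 33 alkylates commercial 5-iodovanillin (K2CO3, DMF) to give 4-{[4-(benzyloxy)-3-methoxybenzyl]oxy}-3-iodo-5-methoxybenzaldehyde F1. NaBH4 in MeOH gives the corresponding benzylic alcohol F2, and TBSCl/imidazole gives its tert-butyldimethylsilyl ether F3. Pd(PPh3)4-catalysed coupling of the aryl iodide with methyl diazoacetate (Et3N, Bu4NBr, MeCN) gives the aryl diazoacetate F4.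

A chiral dirhodium tetracarboxylate of the Rh2(PTTL)4 type, taken in the enantiomeric form that delivers 2S, then inserts the carbenoid into the activated OCH2Ar bond to give the cis-(2S,3R) dihydrobenzofuran ester F5. NaOMe in MeOH epimerises C3 to the trans-(2S,3S) ester F6. LiAlH4 gives the trans-(2S,3R) primary alcohol F7, and NaH/BnBr returns 22.

**Second, step 10.** The carbenoid may be diverted before it inserts into a hindered secondary hydroxyl group. Possible diversions are Wolff rearrangement, hydride abstraction from the electron-rich benzylic carbinol, and attack on arenes or benzyl ether oxygens.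

The fallback makes the ether by alkoxide alkylation and then builds the pyrone around it. It sets out from 17 and comes back at 18. NaH and tert-butyl bromoacetate (THF/DMF, 0 °C) give, with retention at C1, the tert-butyl alkoxyacetate F8. Separately, tert-butyldimethyl(prop-2-yn-1-yloxy)silane is lithiated (n-BuLi) and trapped with N-methoxy-N-methylcarbamoyl chloride to give the Weinreb ynamide F9. Deprotonation of F8 with LiN(SiMe3)2 at -78 °C and Claisen-type acylation with F9 gives the tert-butyl 2-alkoxy-3-oxohex-4-ynoate F10. (SPhos)AuNTf2 in MeNO2/AcOH then triggers 6-endo-dig attack of the ester carbonyl on the activated ynone with loss of the tert-butyl group and gives 18.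

**Third, step 9.** The allenylzinc may lose benzyloxide by 1,4-elimination or partly racemise. Anti/syn discrimination may also be weak with an aromatic aldehyde.

The fallback uses an isolable, covalent allenylboron reagent with additional catalyst control. It sets out from 13 and comes back at 17. ClCO2Me/pyridine gives the propargylic methyl carbonate F11. CuOtBu/Xantphos-catalysed anti-SN2' borylation with B2pin2 gives the configurationally stable 1-boryl-1-silylallene F12. Allenylboration of 15 through a closed six-membered transition state, accelerated by the matched enantiomer of the BINOL-derived phosphoric acid TRIP (toluene, 0 °C to rt), gives 17 after aqueous work-up.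

**Further compounds**

F1 | step 12 | 4-{[4-(benzyloxy)-3-methoxybenzyl]oxy}-3-iodo-5-methoxybenzaldehyde | COc1cc(C=O)cc(I)c1OCc1ccc(OCc2ccccc2)c(OC)c1
F2 | step 12 | (4-{[4-(benzyloxy)-3-methoxybenzyl]oxy}-3-iodo-5-methoxyphenyl)methanol | COc1cc(CO)cc(I)c1OCc1ccc(OCc2ccccc2)c(OC)c1
F3 | step 12 | tert-butyldimethylsilyl ether of F2 | COc1cc(CO[Si](C)(C)C(C)(C)C)cc(I)c1OCc1ccc(OCc2ccccc2)c(OC)c1
F4 | step 12 | methyl 2-diazo-2-[2-{[4-(benzyloxy)-3-methoxybenzyl]oxy}-5-{[(tert-butyldimethylsilyl)oxy]methyl}-3-methoxyphenyl]acetate | COC(=O)C(=[N+]=[N-])c1cc(CO[Si](C)(C)C(C)(C)C)cc(OC)c1OCc1ccc(OCc2ccccc2)c(OC)c1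
F5 | step 12 | methyl (2S,3R)-cis-2-[4-(benzyloxy)-3-methoxyphenyl]-5-{[(tert-butyldimethylsilyl)oxy]methyl}-7-methoxy-2,3-dihydrobenzofuran-3-carboxylate | CC(C)(C)[Si](C)(C)OCc1cc(OC)c2c(c1)[C@@H](C(=O)OC)[C@@H](c1ccc(OCc3ccccc3)c(OC)c1)O2
F6 | step 12 | methyl (2S,3S)-trans-2-[4-(benzyloxy)-3-methoxyphenyl]-5-{[(tert-butyldimethylsilyl)oxy]methyl}-7-methoxy-2,3-dihydrobenzofuran-3-carboxylate | CC(C)(C)[Si](C)(C)OCc1cc(OC)c2c(c1)[C@H](C(=O)OC)[C@@H](c1ccc(OCc3ccccc3)c(OC)c1)O2
F7 | step 12 | [(2S,3R)-2-[4-(benzyloxy)-3-methoxyphenyl]-5-{[(tert-butyldimethylsilyl)oxy]methyl}-7-methoxy-2,3-dihydrobenzofuran-3-yl]methanol | CC(C)(C)[Si](C)(C)OCc1cc(OC)c2c(c1)[C@H](CO)[C@@H](c1ccc(OCc3ccccc3)c(OC)c1)O2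
F8 | step 10 | tert-butyl 2-{[(1S,2R)-1-[4-(benzyloxy)-3-methoxyphenyl]-2-[(benzyloxy)methyl]-4-(trimethylsilyl)but-3-yn-1-yl]oxy}acetate | C[Si](C)(C)C#C[C@H](COCc1ccccc1)[C@@H](c1ccc(OCc2ccccc2)c(OC)c1)OCC(=O)OC(C)(C)C
F9 | step 10 | 4-[(tert-butyldimethylsilyl)oxy]-N-methoxy-N-methylbut-2-ynamide | CON(C)C(=O)C#CCO[Si](C)(C)C(C)(C)C
F10 | step 10 | tert-butyl 2-{[(1S,2R)-1-[4-(benzyloxy)-3-methoxyphenyl]-2-[(benzyloxy)methyl]-4-(trimethylsilyl)but-3-yn-1-yl]oxy}-6-[(tert-butyldimethylsilyl)oxy]-3-oxohex-4-ynoate (epimers at the acidic C2) | C[Si](C)(C)C#C[C@H](COCc1ccccc1)[C@@H](c1ccc(OCc2ccccc2)c(OC)c1)OC(C(=O)OC(C)(C)C)C(=O)C#CCO[Si](C)(C)C(C)(C)C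
F11 | step 9 | (S)-1-(benzyloxy)-4-(trimethylsilyl)but-3-yn-2-yl methyl carbonate | C[Si](C)(C)C#C[C@H](OC(=O)OC)COCc1ccccc1
F12 | step 9 | (aR)-2-[4-(benzyloxy)-1-(trimethylsilyl)buta-1,2-dien-1-yl]-4,4,5,5-tetramethyl-1,3,2-dioxaborolane | C[Si](C)(C)C(B1OC(C)(C)C(C)(C)O1)=[C@]=C([H])COCc1ccccc1
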